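The closed, stirred, isothermal flask held free monomer, initiator and slightly more impurity. Propagation is first order in the living end, so I looked for one concentration, the living end L, which makes free monomer decay as a pseudo-first-order species with constant k·L, k being the propagation rate constant.

free monomer 0.053 M; initiator 0.19 mM; impurity 0.20 mM; time 4.0 min

    free monomer + initiator → living end + monomer in chains (k1 = 31 M⁻¹ s⁻¹)
    free monomer + living end → monomer in chains + living end, rate k2*[living end]*[free monomer] (k2 = 200 M⁻¹ s⁻¹)
    initiator → spent initiator A (k3 = 0.19 s⁻¹)
    initiator + impurity → spent initiator B (k4 = 2.1 × 10⁵ M⁻¹ s⁻¹)

- average number of monomer units in a chain (chains begun, living or dead) at 4.0 min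
- part of the free monomer that has reacted at 4.0 min

- the average divides the monomer in chains by the number of chains begun, living and dead together
- run time (flask): 4.0 min

The bench rule says one impurity kills one initiator and the surplus starts chains. Here the impurity exceeded the initiator by 0.0100 mM, so the rule promised no chains. It needs the impurity to outrun the other initiator losses, and that ends near 0.00873 mM, Y_c, the crossover impurity concentration at which scavenging equals initiation and decay together, free monomer taken at its charge. The excess was just 1.15 times Y_c, so I did not trust the rule for this flask.

I therefore balanced the initiator charge against the impurity used plus Y_c·ln(impurity charge/Y_e), where Y_e is the impurity left. Two passes, starting with Y_c inside the logarithm, gave Y_e as 0.0373 mM, then 0.0246 mM. Initiation's share of the leak, 0.00782 mM times that logarithm, gave L = 1.64 × 10⁻⁵ M. The half-life of initiator by decay alone, 0.061 min, is far shorter than the run, so I held L constant. That gave k·L·t = 0.786, a conversion of 54.4% and an average of 1760 units.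

The forecast gave 1790 and 52.6%: “That fixed number of living ends then consumes monomer first-order”.

The simulation of this flask gave 1790 and 52.6%, with the living end at 1.56 × 10⁻⁵ M and the impurity at 3.13 times Y_c after 4.00 min. The neighbouring flask, charged with 1.1 × 10⁻⁴ M of initiator, has the same Y_c, since free monomer and the constants were unchanged. One pass from its impurity excess gave Y_e = 0.0970 mM and L = 5.66 × 10⁻⁶ M, hence 23.8% conversion and 2230 units. That flask read 5.71 × 10⁻⁶ M of living end, 24.0% conversion and 2230 units.

(The constants used here are made up; what happens was integrated by code.)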